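Readings and results were generated by integration on assumed constants, and the scatter is random.

Over 15 h, the flask's ledger for E, the limiting reagent, needs one rate and one loss entry, both read from the earlier runs.

all flasks: Z 3.7 mM (held)

|  | E | remark | time |
|---|---|---|---|
| Friday's | 0.025 M | run made earlier |  |
| Sunday's | 0.038 M | run made earlier |  |
| flask | 0.050 M |  | 15 h |

| run | time / h | X / % | E / % |
|---|---|---|---|
| Friday's | 1.50 | 4.8 | 96.0 |
| Friday's | 3.00 | 8.3 | 91.1 |
| Friday's | 5.00 | 14.9 | 84.8 |
| Friday's | 6.00 | 16.5 | 82.5 |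
| Friday's | 8.00 | 22.1 | 75.9 |
| Friday's | 10.0 | 27.1 | 70.7 |
| Friday's | 12.0 | 30.8 | 66.6 |
| Sunday's | 1.00 | 3.2 | 98.6 |
| Sunday's | 1.33 | 1.9 | 98.1 |
| Sunday's | 2.00 | 6.1 | 93.1 |
| Sunday's | 3.00 | 8.9 | 92.2 |
| Sunday's | 5.00 | 14.1 | 85.5 |
| Sunday's | 8.00 | 20.6 | 75.9 |
| Sunday's | 12.0 | 30.3 | 67.7 |

(scatter of a reading: 1 percentage point)

- a species is counted by the E in it: one L counts as two
- at the start none of D is dissolved
- candidate steps: D + X -> J; Z <-> D; E + X -> L; 2 D -> Q; E + D -> X

- how much X there is at 15 h, in percent of the E charged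
- the change that raises the amount of X at 15 h, in percent of the E charged most ("none" if none brings more than 2 percentage points) (ash / maple / none)
- amount of X at 15 h, in percent of the E charged, after ash

- ash: doubling the saturation concentration of Z, all else as stated
- maple: doubling the transfer coefficient of Z, all else as stated

The E column gives the opening entry. Friday's run reads 0.0339 h⁻¹ and Sunday's 0.0325 h⁻¹ at 12.0 h, about equal at charges of 0.025 M and 0.038 M, so E behaves as pseudo-first-order. I carry their mean, k, the fractional loss of E per hour at steady cD, as 0.0332 h⁻¹. By this k I reckon the flask to keep 60.8% as E.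

The second entry is E counted in neither E nor X. Z and D carry no E, and neither does Q, so J and L hold this gap, which reads 2.3 percentage points as the mean of the two runs at 12.0 h. Both are fed by X, which grows along k·t, so I scale the gap with the square of k·t, to 3.6 points. The books close with X at 35.6%.

Under ash, if cD follows saturation, k becomes 0.0664 h⁻¹, E keeps 36.9%, the gap reaches 14 points, and X stands at 48.7%.

The forecast gives 34.5%, chooses ash and puts it at 48.5%, close to but not the same as my figures: “Maple does little.”

The flask gives 34.2%. Ash gives 51.9%, a gain of 18 points against 2.9 points for maple, so the choice is ash.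

    D + X → J (k = 2.30 M⁻¹ h⁻¹)
    Z ⇌ D, rate k2*(csat - [D]) (kL = 2.30 h⁻¹)
    E + X → L (k = 0.150 M⁻¹ h⁻¹)
    2 D → Q (k = 22.0 M⁻¹ h⁻¹)
    E + D → X (k = 11.0 M⁻¹ h⁻¹)

The flask's E of 60.9% returns k as 0.0331 h⁻¹, while its J and L together hold 5 points against my 3.6 points. Read at 40 h, the same flask should keep 26.5% of its E by k. It keeps 23%, less than that, with X at 56.1%, J at 10.5% and L at 9.90%.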